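## The problem

Licoriphenone (17) is a deoxybenzoin: a 2,4-dihydroxyphenyl ketone (ring A) is joined through C(=O)–CH2 to a benzene ring B in which every position is different. C1' carries the CH2, C2' a methoxy group, C3' a prenyl group, C4' a methoxy group, C5' a hydrogen and C6' a hydroxyl. There is no stereocentre and no ring to close, so the difficulty lies in regiochemistry on ring B and in functional-group tolerance. The demanding bond is CH2–C1', which has to be made at a carbon lying between OMe and OH on a very electron-rich ring, without touching C5'. Three features forbid rough treatment: the prenyl alkene (hydrogenation, strong acid, electrophiles), the enolisable CH2 between ring B and the carbonyl, and the C6' hydroxyl, which under acid adds to the ketone and dehydrates to a 2-arylbenzofuran. The ring A hydroxyls therefore need a mask that comes off under neither acidic nor reducing conditions. The feature that opens a short route is that the C6' hydroxyl and the C1' chain are neighbours. Without the chain, ring B is 3,5-dimethoxy-4-prenylphenol (6), which has a mirror plane through C3' and C6' and two equivalent ortho carbons, so a [3,3] shift from the phenolic oxygen to its ortho carbon reaches C1' without any regiochemical choice and leaves that oxygen as the C6' hydroxyl.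

## Retrosynthesis

**17 ⇒ 16.** The last bonds cut are the two ring A O–H bonds, which become O–allyl in 16. Ring A must be masked: a free 2-hydroxyl would hydrogen-bond the carbonyl, slow the oxime condensation, and could attack the activated oxime nitrogen in the key step. Acid-labile ethers would expose the finished hydroxy ketone to cyclodehydration, and hydrogenolysis would reduce the prenyl group. Allyl ethers are ionised by zerovalent palladium, the more readily here because both phenoxides are conjugated to the ketone, and a neutral amine accepts the allyl group. The forward step must transfer allyl to the amine and not to the enolisable CH2, so no base is added.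

**16 ⇒ 13 (key disconnection).** The CH2–C1' bond is cut and the C6' oxygen is tied through nitrogen to the carbonyl carbon, giving O-aryl ketoxime ether 13. Forward, N-acylation turns 13 into ene-hydroxylamine 14; its [3,3] shift exchanges the weak N–O bond for the C–C bond; the liberated phenol closes onto the acyl imine to give aminal 15; hydrolysis returns the ketone as 16. The neighbouring cuts (C(=O)–CH2 or C(=O)–ring A) both leave a ring B benzylic or arylacetic fragment, so C1' would have to be functionalised in a separate step and the C6' hydroxyl protected. Here nothing need pre-exist at C1', and the phenol emerges free. The simplification is large: 13 divides into a hydroxylamine of a symmetric phenol and a plain acetophenone. The forward reaction must form a single enamine (assured, since the other substituent on the C=N carbon is ring A) and must stop at the ketone oxidation level before aminal 15 aromatises, which is why the medium is kept basic throughout.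

**13 ⇒ 8 + 12.** The C=N bond is cut to aryloxyamine 8 and ketone 12. This is an ordinary condensation, and either oxime geometry is acceptable because the key step passes through 14. The forward reaction needs acid catalysis weak enough not to start the rearrangement.

**8 ⇒ 6.** The O–N bond is cut to phenol 6, aminated forward as its potassium salt 7 by an electrophilic NH2 donor. Metal-catalysed O-arylation of a hydroxylamine surrogate would instead need ring B as a halide or boronic acid, two or three steps further from 6. The forward reaction must aminate at oxygen and not at the nucleophilic ortho carbons.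

**6 ⇒ 5 ⇒ 2 ⇒ 1 + 3.** The C3'–CH2 bond of the prenyl group is cut. Direct prenylation of 1 would go to oxygen or to the carbons ortho to the hydroxyl. Metalation of silyl ether 2 between its two methoxy groups gives aryllithium 4, which places the prenyl group on the one carbon that preserves the mirror plane. The bulky silyl group hides the acidic proton and keeps the base away from its own ortho positions; fluoride then returns 6 from 5. Both starting materials, 1 and 3, are commodity chemicals.

**12 ⇒ 9 + 10.** Two O–allyl bonds are cut, so two equivalents of 10 are consumed per molecule of 9. The double etherification runs through the mono-ether 11, because the hydrogen-bonded 2-hydroxyl reacts second.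

## Roads not taken

Alternative 1: Ring B is divided into a four-carbon piece, 3-methoxy-2-(3-methylbut-2-enyl)cyclobut-2-en-1-one A1 (C3' to C6'), and a two-carbon piece, the methyl ynol ether A2 (C1' and C2', with the side chain as a silyl-protected carbinol).
- **Forward key step:** heating opens A1, which adds to A2 in a [2+2] sense; 4π opening and 6π closure (Danheiser benzannulation) form C6'–C1' and C2'–C3' and give phenol A3.
- **Merits:** all five substituents of ring B are placed by the polarity of the partners, the C6' hydroxyl emerges free, and the conditions are neutral.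
- **Weak points:** the side chain cannot travel as the ketone, so A2 carries a carbinol stereocentre that serves no purpose. After the annulation the carbinol must be unmasked and oxidised beside a free, oxidation-prone phenol. The methoxymethyl ethers of ring A then have to be removed with acid from exactly the hydroxy ketone that acid cyclodehydrates. Neither A1 nor A2 is purchasable, and the phenol A3 can be acylated by a second molecule of opened A1.
- **Comparison:** the benzannulation is the more dependable key reaction, since it has no cascade to arrest, and that is a real advantage. The chosen plan sets against it an intact, symmetric ring B bought as a benzene, a ketone kept at its final oxidation level, no stereocentre to erase, and roughly half the number of steps.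

Alternative 2: Ring A is cut across C1–C2 and C5–C6, leaving the terminal ynone A4 (complete ring B, C6' hydroxyl as methoxymethyl ether) and the diene 1-methoxy-1,3-bis(trimethylsilyloxy)buta-1,3-diene A5.
- **Forward key step:** a Diels–Alder addition joins the CH2 terminus of A5 to the β-carbon of A4; elimination of the acetal methoxy group and desilylation give the resorcinol ketone A6.
- **Merits:** ring A needs no protecting group, the regiochemistry follows from the polarity of both partners, and the cycloaddition itself is not in doubt.
- **Weak points:** A4 has a CH2 between an electron-rich arene and an ynone carbonyl and is prone to prototropic isomerisation and conjugate addition. More seriously, making A4 still requires a two-carbon acyl chain to be attached at C1' by a separate ortho-functionalisation, so the hard bond is relocated and not solved. The last step is acid cleavage of the methoxymethyl ether of A6 next to the ketone, with the cyclodehydration risk already described.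
- **Comparison:** this road is better in protecting-group economy on ring A. The chosen plan spends its key step on the difficult bond itself and finishes under neutral conditions.

Alternative 3: Both bonds to the carbonyl carbon are cut, giving the benzyl chloride A7, the arylboronic acid A8 and a one-carbon carbonyl unit.
- **Forward key step:** a carbonylative Suzuki–Miyaura coupling (oxidative addition of A7 to zerovalent palladium, carbonyl insertion, transmetalation with A8, reductive elimination) gives the tris(methoxymethyl) ether A9.
- **Merits:** it is the most convergent plan, makes two C–C bonds at once, delivers the ketone directly at the right oxidation level, and uses an established reaction class.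
- **Weak points:** A7 is a 2,4,6-trioxygenated benzyl chloride that ionises very easily and is hard to store. Reaching it from phenol 6 needs protection, ortho-formylation, reduction and chlorination, so the C1' carbon is again installed separately. A8 is an electron-rich, ortho-alkoxy boronic acid prone to protodeboronation, and direct coupling without carbonyl insertion competes. Three methoxymethyl ethers must finally be removed with acid from the benzofuran-prone product.
- **Comparison:** its key step is better established and needs no arrest of a cascade. The chosen plan answers with a shorter sequence (8 steps), no labile benzylic halide, installation of the ortho carbon and release of the phenol in one event, and an acid-free last step.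

Key step: step 7

Assumption: oxime ether 13 is drawn as its E isomer (aryloxy group anti to ring A), the geometry expected for an aryl methyl ketoxime ether; the Z isomer would give the same ene-hydroxylamine 14, so the geometry has no bearing on the route.

## Route

Step 1
Reactants: 1 3,5-dimethoxyphenol
Product: 2 (3,5-dimethoxyphenoxy)triisopropylsilane
Conditions: TIPSCl, imidazole, DMF, rt
Reagents that add atoms: triisopropylsilyl chloride, CC(C)[Si](Cl)(C(C)C)C(C)C
Why: Imidazole-mediated O-silylation of a phenol; the bulky triisopropylsilyl group neither coordinates nor yields to n-BuLi, so the next step metalates between the methoxy groups.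

Step 2
Reactants: 2 (3,5-dimethoxyphenoxy)triisopropylsilane; 3 prenyl bromide (1-bromo-3-methylbut-2-ene)
Product: 5 [3,5-dimethoxy-4-(3-methylbut-2-enyl)phenoxy]triisopropylsilane, via 2,6-dimethoxy-4-(triisopropylsilyloxy)phenyllithium 4 (not isolated)
Conditions: n-BuLi, THF, 0 °C to rt; then 3, −78 °C to rt
Reagents that add atoms: none
Why: Directed ortho-metalation: the C–H flanked by two methoxy groups is the most acidic and best coordinated site, as in 1,3-dimethoxybenzene, while the shielded silyloxy oxygen directs poorly. Aryllithium 4 is then alkylated by SN2 displacement at the primary allylic carbon of 3.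

Step 3
Reactants: 5 [3,5-dimethoxy-4-(3-methylbut-2-enyl)phenoxy]triisopropylsilane
Product: 6 3,5-dimethoxy-4-(3-methylbut-2-enyl)phenol
Conditions: TBAF, THF, 0 °C
Reagents that add atoms: none
Why: Fluoride cleavage of an aryl silyl ether; nothing else in 5 responds to fluoride.

Step 4
Reactants: 6 3,5-dimethoxy-4-(3-methylbut-2-enyl)phenol
Product: 8 O-[3,5-dimethoxy-4-(3-methylbut-2-enyl)phenyl]hydroxylamine, via potassium 3,5-dimethoxy-4-(3-methylbut-2-enyl)phenoxide 7 (not isolated)
Conditions: KOt-Bu, DMF, 0 °C; then O-(2,4-dinitrophenyl)hydroxylamine, 0 °C to rt
Reagents that add atoms: O-(2,4-dinitrophenyl)hydroxylamine, NOc1ccc(cc1[N+](=O)[O-])[N+](=O)[O-]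
Why: Electrophilic amination of a phenoxide: the oxygen of 7 displaces 2,4-dinitrophenoxide from nitrogen, the established route to O-arylhydroxylamines with donor-substituted rings. The alkene and methyl ethers are inert to the reagent, and 8 should be carried into step 6 without storage.

Step 5
Reactants: 9 2,4-dihydroxyacetophenone; 10 allyl bromide (3-bromoprop-1-ene)
Product: 12 1-[2,4-bis(prop-2-enyloxy)phenyl]ethanone, via 1-[2-hydroxy-4-(prop-2-enyloxy)phenyl]ethanone 11 (not isolated)
Conditions: 10 (2.5 equiv), K2CO3, DMF, 60 °C
Reagents that add atoms: allyl bromide (second equivalent, the same compound as 10), C=CCBr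
Why: Twofold Williamson ether synthesis that consumes two equivalents of allyl bromide: the first alkylates the more acidic, unhindered 4-hydroxyl to give 11, and the second alkylates the hydrogen-bonded 2-hydroxyl in warm DMF. The temperature is far below that at which aryl allyl ethers undergo Claisen rearrangement.

Step 6
Reactants: 8 O-[3,5-dimethoxy-4-(3-methylbut-2-enyl)phenyl]hydroxylamine; 12 1-[2,4-bis(prop-2-enyloxy)phenyl]ethanone
Product: 13 (E)-1-[2,4-bis(prop-2-enyloxy)phenyl]ethanone O-[3,5-dimethoxy-4-(3-methylbut-2-enyl)phenyl]oxime
Conditions: PPTS (cat.), EtOH, 4 Å molecular sieves, 40 °C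
Reagents that add atoms: none
Why: Oxime ether formation by condensation of an O-substituted hydroxylamine with a ketone, driven by the sieves; the acid is kept weak so that 13 does not begin to rearrange. The E isomer is expected, though either isomer serves.

Step 7
Reactants: 13 (E)-1-[2,4-bis(prop-2-enyloxy)phenyl]ethanone O-[3,5-dimethoxy-4-(3-methylbut-2-enyl)phenyl]oxime
Product: 16 1-[2,4-bis(prop-2-enyloxy)phenyl]-2-[6-hydroxy-2,4-dimethoxy-3-(3-methylbut-2-enyl)phenyl]ethanone, via N-trifluoroacetyl ene-hydroxylamine 14 (not isolated), via cyclic trifluoroacetamido aminal 15 (not isolated)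
Conditions: (CF3CO)2O, Et3N, CH2Cl2, 0 °C to rt; then K2CO3, MeOH–H2O, rt; pH 6 phosphate buffer
Reagents that add atoms: water, O
Why: Trifluoroacetylation of the oxime nitrogen and removal of a methyl proton by Et3N give the N-acyl ene-hydroxylamine 14, the only enamine possible because the other substituent on the C=N carbon is ring A. In 14 the six atoms ortho-C, ipso-C, O, N, C and CH2 can adopt a chair-like array, and a [3,3] sigmatropic shift, driven by exchange of the weak N–O bond for a C–C bond and accelerated by the acyl group and the electron-rich aryloxy ring, joins CH2 to C1' at or below room temperature. The cyclohexadienone so formed tautomerises to the phenol, whose oxygen adds 5-exo to the N-acyl imine to give the racemic aminal 15; this transient dihydrofuran ring is not kept and its one stereocentre is of no consequence. The closest known reaction type is the trifluoroacetyl-promoted rearrangement of O-aryl ketoxime ethers, the oxygen counterpart of the Fischer indole synthesis, which without strong acid halts at aminals of the type of 15. Carbonate in aqueous methanol then cleaves the trifluoroacetamide or opens the aminal by expulsion of phenoxide, and hydrolysis of the resulting imine delivers ketone 16 and trifluoroacetamide. Regiochemistry needs no control, since the two ortho carbons of the aryloxy group are equivalent and the para carbon is blocked by the prenyl group. The selectivity that matters is to stop before the aminal ionises at C2 and aromatises, which the 2,4-dialkoxyphenyl group would assist under acid; excess amine during acylation, basic hydrolysis and a buffered work-up are there to prevent it.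

Step 8
Reactants: 16 1-[2,4-bis(prop-2-enyloxy)phenyl]-2-[6-hydroxy-2,4-dimethoxy-3-(3-methylbut-2-enyl)phenyl]ethanone
Product: 17 licoriphenone, 1-(2,4-dihydroxyphenyl)-2-[6-hydroxy-2,4-dimethoxy-3-(3-methylbut-2-enyl)phenyl]ethanone
Conditions: Pd(PPh3)4 (5 mol %), morpholine, THF, rt
Reagents that add atoms: none
Why: Palladium-catalysed deallylation of the Tsuji–Trost type: zerovalent palladium ionises both aryl allyl ethers, whose phenoxides are good leaving groups because they are conjugated to the ketone, and morpholine traps the π-allyl unit. The neutral amine medium avoids both acid (cyclodehydration) and enolate formation (allyl transfer to the CH2), and the prenyl group, which has no leaving group, is untouched.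

## Compound list

1 | 3,5-dimethoxyphenol | COc1cc(O)cc(OC)c1 | starting material
2 | (3,5-dimethoxyphenoxy)triisopropylsilane | COc1cc(O[Si](C(C)C)(C(C)C)C(C)C)cc(OC)c1 | intermediate
3 | prenyl bromide (1-bromo-3-methylbut-2-ene) | CC(C)=CCBr | starting material
4 | 2,6-dimethoxy-4-(triisopropylsilyloxy)phenyllithium | [Li]c1c(OC)cc(O[Si](C(C)C)(C(C)C)C(C)C)cc1OC | intermediate
5 | [3,5-dimethoxy-4-(3-methylbut-2-enyl)phenoxy]triisopropylsilane | COc1cc(O[Si](C(C)C)(C(C)C)C(C)C)cc(OC)c1CC=C(C)C | intermediate
6 | 3,5-dimethoxy-4-(3-methylbut-2-enyl)phenol | COc1cc(O)cc(OC)c1CC=C(C)C | intermediate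
7 | potassium 3,5-dimethoxy-4-(3-methylbut-2-enyl)phenoxide | [K+].[O-]c1cc(OC)c(CC=C(C)C)c(OC)c1 | intermediate
8 | O-[3,5-dimethoxy-4-(3-methylbut-2-enyl)phenyl]hydroxylamine | NOc1cc(OC)c(CC=C(C)C)c(OC)c1 | intermediate
9 | 2,4-dihydroxyacetophenone | CC(=O)c1ccc(O)cc1O | starting material
10 | allyl bromide (3-bromoprop-1-ene) | C=CCBr | starting material
11 | 1-[2-hydroxy-4-(prop-2-enyloxy)phenyl]ethanone | CC(=O)c1ccc(OCC=C)cc1O | intermediate
12 | 1-[2,4-bis(prop-2-enyloxy)phenyl]ethanone | CC(=O)c1ccc(OCC=C)cc1OCC=C | intermediate
13 | (E)-1-[2,4-bis(prop-2-enyloxy)phenyl]ethanone O-[3,5-dimethoxy-4-(3-methylbut-2-enyl)phenyl]oxime | C/C(=N\Oc1cc(OC)c(CC=C(C)C)c(OC)c1)c1ccc(OCC=C)cc1OCC=C | intermediate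
14 | N-{1-[2,4-bis(prop-2-enyloxy)phenyl]ethenyl}-N-[3,5-dimethoxy-4-(3-methylbut-2-enyl)phenoxy]-2,2,2-trifluoroacetamide | C=C(c1ccc(OCC=C)cc1OCC=C)N(Oc1cc(OC)c(CC=C(C)C)c(OC)c1)C(=O)C(F)(F)F | intermediate
15 | racemic N-{2-[2,4-bis(prop-2-enyloxy)phenyl]-4,6-dimethoxy-5-(3-methylbut-2-enyl)-2,3-dihydro-1-benzofuran-2-yl}-2,2,2-trifluoroacetamide | COc1cc2OC(NC(=O)C(F)(F)F)(c3ccc(OCC=C)cc3OCC=C)Cc2c(OC)c1CC=C(C)C | intermediate
16 | 1-[2,4-bis(prop-2-enyloxy)phenyl]-2-[6-hydroxy-2,4-dimethoxy-3-(3-methylbut-2-enyl)phenyl]ethanone | COc1cc(O)c(CC(=O)c2ccc(OCC=C)cc2OCC=C)c(OC)c1CC=C(C)C | intermediate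
17 | licoriphenone, 1-(2,4-dihydroxyphenyl)-2-[6-hydroxy-2,4-dimethoxy-3-(3-methylbut-2-enyl)phenyl]ethanone | COc1cc(O)c(CC(=O)c2ccc(O)cc2O)c(OC)c1CC=C(C)C | target

## Step count and risk

Total: 8 steps. Longest linear sequence: 7 steps (steps 1, 2, 3, 4, 6, 7, 8, from 1 to 17); the ring A branch (step 5) joins at step 6.

**Step 7 (key step).** The most likely failure is that the cascade does not stop at the ketone level. Aminal 15 may ionise at C2 and aromatise by loss of its nitrogen substituent, because the 2,4-dialkoxyphenyl group stabilises positive charge there, or the hydrolysis may stall at an enamide. The fallback replaces the sigmatropic bond formation by a cross-coupling; it sets out from 6 and 9 and rejoins the route at 17.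
- 6 is brominated at one of its two equivalent open ring positions (N-bromosuccinimide, CH2Cl2, −78 °C) to 2-bromo-3,5-dimethoxy-4-(3-methylbut-2-enyl)phenol F1.
- 9 is silylated (i-Pr3SiOSO2CF3, 2,6-lutidine, CH2Cl2) to 1-[2,4-bis(triisopropylsilyloxy)phenyl]ethanone F2. F2 is used in place of 12 because zerovalent palladium and an enolate would transfer the allyl groups of 12 to carbon.
- Palladium-catalysed enolate arylation of F2 with the free bromophenol F1 (Pd2(dba)3, a bulky dialkylbiarylphosphine, NaOt-Bu, toluene, 80 °C) gives 1-[2,4-bis(triisopropylsilyloxy)phenyl]-2-[6-hydroxy-2,4-dimethoxy-3-(3-methylbut-2-enyl)phenyl]ethanone F3. This reaction class gives α-(2-hydroxyaryl) ketones, which cyclise only when acid is added.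
- TBAF in THF removes both silyl groups to give 17.

**Step 4.** The most likely failure is amination at carbon instead of oxygen, since the ortho carbons of phenoxide 7 are strongly nucleophilic. Attack of the phenoxide on the dinitroarene ring and N–O cleavage of 8 on standing are further risks. The fallback sets out from 6 and 12 and rejoins at 13, bypassing 8.
- 6 is converted with (CF3SO2)2O and pyridine to 3,5-dimethoxy-4-(3-methylbut-2-enyl)phenyl trifluoromethanesulfonate F4.
- Miyaura borylation (B2pin2, PdCl2(dppf), KOAc, dioxane, 80 °C) gives 2-[3,5-dimethoxy-4-(3-methylbut-2-enyl)phenyl]-4,4,5,5-tetramethyl-1,3,2-dioxaborolane F5.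
- 12 is oximated (NH2OH·HCl, NaOAc, EtOH) to (E)-1-[2,4-bis(prop-2-enyloxy)phenyl]ethanone oxime F6.
- Chan–Lam O-arylation of F6 with F5 (Cu(OAc)2 (cat.), pyridine, air, 4 Å sieves, 1,2-dichloroethane) gives 13.

**Step 6.** The most likely failure is slow or incomplete condensation, because the carbonyl of 12 is deactivated by two alkoxy donors and shielded by the ortho allyloxy group. Strengthening the acid to compensate risks premature, uncontrolled rearrangement of 13. The fallback sets out from 12 and rejoins at 13: 12 is converted (HC(OMe)3, TsOH (cat.), MeOH) to its dimethyl ketal 1-(1,1-dimethoxyethyl)-2,4-bis(prop-2-enyloxy)benzene F7, which ionises readily to an oxocarbenium ion and exchanges with 8 under PPTS catalysis in toluene at 50 °C with removal of methanol.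

**Step 2.** The most likely failure is loss of regiocontrol in the alkylation (attack at the tertiary terminus of the prenyl unit, halogen–metal exchange or elimination) or incomplete metalation. Less likely is metalation next to the silyloxy group followed by silyl migration from oxygen to carbon. The fallback sets out from 2 through 4 and rejoins at 5: 4 is quenched with allyl bromide 10, for which both modes of allylic substitution give the same product, to [3,5-dimethoxy-4-(prop-2-enyl)phenoxy]triisopropylsilane F8. Cross-metathesis with 2-methylbut-2-ene (second-generation Grubbs catalyst, CH2Cl2, 40 °C) then gives 5.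

## Further compounds

F1 | step 7 | 2-bromo-3,5-dimethoxy-4-(3-methylbut-2-enyl)phenol | COc1cc(O)c(Br)c(OC)c1CC=C(C)C
F2 | step 7 | 1-[2,4-bis(triisopropylsilyloxy)phenyl]ethanone | CC(=O)c1ccc(O[Si](C(C)C)(C(C)C)C(C)C)cc1O[Si](C(C)C)(C(C)C)C(C)C
F3 | step 7 | 1-[2,4-bis(triisopropylsilyloxy)phenyl]-2-[6-hydroxy-2,4-dimethoxy-3-(3-methylbut-2-enyl)phenyl]ethanone | COc1cc(O)c(CC(=O)c2ccc(O[Si](C(C)C)(C(C)C)C(C)C)cc2O[Si](C(C)C)(C(C)C)C(C)C)c(OC)c1CC=C(C)C
F4 | step 4 | 3,5-dimethoxy-4-(3-methylbut-2-enyl)phenyl trifluoromethanesulfonate | COc1cc(OS(=O)(=O)C(F)(F)F)cc(OC)c1CC=C(C)C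
F5 | step 4 | 2-[3,5-dimethoxy-4-(3-methylbut-2-enyl)phenyl]-4,4,5,5-tetramethyl-1,3,2-dioxaborolane | COc1cc(B2OC(C)(C)C(C)(C)O2)cc(OC)c1CC=C(C)C
F6 | step 4 | (E)-1-[2,4-bis(prop-2-enyloxy)phenyl]ethanone oxime | C/C(=N\O)c1ccc(OCC=C)cc1OCC=C
F7 | step 6 | 1-(1,1-dimethoxyethyl)-2,4-bis(prop-2-enyloxy)benzene | COC(C)(OC)c1ccc(OCC=C)cc1OCC=C
F8 | step 2 | [3,5-dimethoxy-4-(prop-2-enyl)phenoxy]triisopropylsilane | COc1cc(O[Si](C(C)C)(C(C)C)C(C)C)cc(OC)c1CC=C
A1 | alternative 1 | 3-methoxy-2-(3-methylbut-2-enyl)cyclobut-2-en-1-one | COC1=C(CC=C(C)C)C(=O)C1
A2 | alternative 1 | racemic {1-[2,4-bis(methoxymethoxy)phenyl]-4-methoxybut-3-ynyloxy}(tert-butyl)dimethylsilane | COC#CCC(O[Si](C)(C)C(C)(C)C)c1ccc(OCOC)cc1OCOC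
A3 | alternative 1 | racemic 2-{2-[2,4-bis(methoxymethoxy)phenyl]-2-(tert-butyldimethylsilyloxy)ethyl}-3,5-dimethoxy-4-(3-methylbut-2-enyl)phenol | COc1cc(O)c(CC(O[Si](C)(C)C(C)(C)C)c2ccc(OCOC)cc2OCOC)c(OC)c1CC=C(C)C
A4 | alternative 2 | 1-[2,4-dimethoxy-6-(methoxymethoxy)-3-(3-methylbut-2-enyl)phenyl]but-3-yn-2-one | COCOc1cc(OC)c(CC=C(C)C)c(OC)c1CC(=O)C#C
A5 | alternative 2 | 1-methoxy-1,3-bis(trimethylsilyloxy)buta-1,3-diene | COC(O[Si](C)(C)C)=CC(O[Si](C)(C)C)=C
A6 | alternative 2 | 1-(2,4-dihydroxyphenyl)-2-[2,4-dimethoxy-6-(methoxymethoxy)-3-(3-methylbut-2-enyl)phenyl]ethanone | COCOc1cc(OC)c(CC=C(C)C)c(OC)c1CC(=O)c1ccc(O)cc1O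
A7 | alternative 3 | 2,4-dimethoxy-6-(methoxymethoxy)-3-(3-methylbut-2-enyl)benzyl chloride | COCOc1cc(OC)c(CC=C(C)C)c(OC)c1CCl
A8 | alternative 3 | [2,4-bis(methoxymethoxy)phenyl]boronic acid | COCOc1ccc(B(O)O)c(OCOC)c1
A9 | alternative 3 | 1-[2,4-bis(methoxymethoxy)phenyl]-2-[2,4-dimethoxy-6-(methoxymethoxy)-3-(3-methylbut-2-enyl)phenyl]ethanone | COCOc1cc(OC)c(CC=C(C)C)c(OC)c1CC(=O)c1ccc(OCOC)cc1OCOC
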